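The 4-pyranone ring (O1, C2–C6) is cut at C2=C3. C2 carries O1 and OMe, so it stands at the carbonic acid level and is read as the carbonyl carbon of a methyl carbonate. C3, alpha to the C4 ketone, is read as an acyl-stabilised phosphorus ylide carbon. One thermal intramolecular Wittig olefination then forms C2=C3, closes the ring and puts the methoxy group in place. This avoids the regiochemically ambiguous O-methylation of a 4-hydroxy-2-pyranone. The precursor is the Z enol methyl carbonate of a 2-methyl-1,3-diketone whose second carbonyl bears C(Me)=PPh3. Its side chain already ends in the acetate, so ring closure gives the target itself.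

Key step: step 5

Assumption: oxacyclotridecan-2-one, the lactone of 12-hydroxydodecanoic acid, is taken as a purchasable chemical; atoms of open-chain intermediates are referred to by the numbers they will carry in the ring (O1, C2, C3, C4, C5, C6).

Step 1
Reactants: 1 triphenylphosphine; 2 2-bromopentan-3-one (racemic)
Product: 4 2-(triphenylphosphoranylidene)pentan-3-one, via phosphonium bromide 3 (not isolated)
Conditions: PhMe, 100 °C; evaporation, then 2 M aq NaOH, CH2Cl2, rt
Reagents that add atoms: none
Why: SN2 quaternisation of the phosphine by the α-bromo ketone, followed by removal of the acidic P–CH–C=O proton, is the standard preparation of a water-tolerant acyl-stabilised Wittig ylide, and the stereocentre of 2 and 3 disappears at the planar ylide carbon.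

Step 2
Reactants: 4 2-(triphenylphosphoranylidene)pentan-3-one; 5 oxacyclotridecan-2-one
Product: 7 16-hydroxy-4-methyl-2-(triphenylphosphoranylidene)hexadecane-3,5-dione (racemic), via lithiated ylide 6 (not isolated)
Conditions: 4 (2.2 equiv), LiN(i-Pr)2 (2.2 equiv), THF, −78 °C; then 5 (1 equiv), −78 → 0 °C; aq NH4Cl; surplus 4 recovered
Reagents that add atoms: none
Why: In this crossed Claisen-type C-acylation the α′-CH2 is the most acidic site of the keto ylide, its lithium enolate attacks the lactone carbonyl through carbon, ring opening frees the chain alkoxide, and the second equivalent of 6 absorbs the acidic C5–H of the new 1,3-diketone; C5 forms as a labile racemate that is erased in step 4.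

Step 3
Reactants: 7 16-hydroxy-4-methyl-2-(triphenylphosphoranylidene)hexadecane-3,5-dione
Product: 8 13-methyl-12,14-dioxo-15-(triphenylphosphoranylidene)hexadecyl acetate (racemic)
Conditions: Ac2O (1.2 equiv), pyridine, CH2Cl2, 0 °C → rt; aq Na2CO3 wash
Reagents that add atoms: acetic anhydride, CC(=O)OC(C)=O
Why: In this pyridine-mediated O-acetylation the unhindered primary alcohol is by far the fastest acyl acceptor, the 2-methyl-1,3-diketone sits mainly in its keto form, and the fully substituted stabilised ylide can only be acylated or protonated reversibly, so the carbonate wash should return it intact.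

Step 4
Reactants: 8 13-methyl-12,14-dioxo-15-(triphenylphosphoranylidene)hexadecyl acetate; 9 methyl chloroformate
Product: 11 (Z)-16-acetoxy-4-methyl-3-oxo-2-(triphenylphosphoranylidene)hexadec-4-en-5-yl methyl carbonate, via sodium enolate 10 (not isolated)
Conditions: NaH (1.0 equiv), THF, 0 °C; then 9 (1.0 equiv), −20 → 0 °C; filtration through Celite under Ar, evaporation
Reagents that add atoms: none
Why: This is O-acylation of a chelated sodium 1,3-diketonate by a hard chloroformate (enol carbonate formation): the new charge rests mainly on the oxygen at C6, because the C4 oxygen is already fed by the ylide and shielded by PPh3 and C5 is hindered, and the U-shaped chelate places the carbonate cis to the acyl group and so sets the Z geometry.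

Step 5
Reactants: 11 (Z)-16-acetoxy-4-methyl-3-oxo-2-(triphenylphosphoranylidene)hexadec-4-en-5-yl methyl carbonate
Product: 12 11-(6-methoxy-3,5-dimethyl-4-oxo-4H-pyran-2-yl)undecyl acetate
Conditions: dry degassed PhMe (0.02 M), 110 °C, Ar
Reagents that add atoms: none
Why: Proposed new method: the ylide carbon C3 adds to the carbonate carbonyl C2, the alkoxide so formed binds phosphorus, and the fused oxaphosphetane breaks down to Ph3P=O and the C2=C3 double bond, with OMe and O1 left on C2. The closest known reaction type is the intramolecular Wittig olefination of aryl and enol ester carbonyls by acyl-stabilised ylides, which builds chromones, benzofurans and 4-pyranones; a carbonate carbonyl, a weaker electrophile, has not been shown to take part. The one ring closes in the 6-(enolendo)-exo-trig mode, with the C3=C4 enolate unit of the ylide inside the new six-membered ring and the C2=O bond outside it, a geometry that is allowed at this ring size. No stereocentre is formed; the only stereochemical demand is the Z enol carbonate geometry fixed in step 4, which keeps C2 within bonding distance of C3. The step needs olefination to beat O-to-C migration of the CO2Me group and loss of methoxide from the tetrahedral adduct, and the substrate helps because C3 is fully substituted, so the migration product is a phosphonium enolate betaine that has no proton to lose and can only fall back to the same adduct, while a non-polar, salt-free medium disfavours every charge-separating exit. Irreversible P=O formation and the gain of the conjugated vinylogous carbonate of the pyranone should then drain these equilibria toward 12.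

Compound list
1 | triphenylphosphine | c1ccc(cc1)P(c1ccccc1)c1ccccc1 | starting material
2 | 2-bromopentan-3-one (racemic) | CCC(=O)C(C)Br | starting material
3 | (3-oxopentan-2-yl)triphenylphosphonium bromide (racemic) | CCC(=O)C(C)[P+](c1ccccc1)(c1ccccc1)c1ccccc1.[Br-] | intermediate
4 | 2-(triphenylphosphoranylidene)pentan-3-one | CCC(=O)C(C)=P(c1ccccc1)(c1ccccc1)c1ccccc1 | intermediate
5 | oxacyclotridecan-2-one (12-dodecanolide) | O=C1CCCCCCCCCCCO1 | starting material
6 | lithium 4-(triphenylphosphoranylidene)pent-2-en-3-olate (lithiated ylide) | [Li+].[O-]C(=CC)C(C)=P(c1ccccc1)(c1ccccc1)c1ccccc1 | intermediate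
7 | 16-hydroxy-4-methyl-2-(triphenylphosphoranylidene)hexadecane-3,5-dione (racemic, labile at C4 of the chain) | OCCCCCCCCCCCC(=O)C(C)C(=O)C(C)=P(c1ccccc1)(c1ccccc1)c1ccccc1 | intermediate
8 | 13-methyl-12,14-dioxo-15-(triphenylphosphoranylidene)hexadecyl acetate (racemic, labile at C13 of the chain) | CC(=O)OCCCCCCCCCCCC(=O)C(C)C(=O)C(C)=P(c1ccccc1)(c1ccccc1)c1ccccc1 | intermediate
9 | methyl chloroformate | COC(=O)Cl | starting material
10 | sodium (Z)-16-acetoxy-4-methyl-3-oxo-2-(triphenylphosphoranylidene)hexadec-4-en-5-olate | [Na+].[O-]/C(CCCCCCCCCCCOC(C)=O)=C(/C)C(=O)C(C)=P(c1ccccc1)(c1ccccc1)c1ccccc1 | intermediate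
11 | (Z)-16-acetoxy-4-methyl-3-oxo-2-(triphenylphosphoranylidene)hexadec-4-en-5-yl methyl carbonate | COC(=O)O/C(CCCCCCCCCCCOC(C)=O)=C(/C)C(=O)C(C)=P(c1ccccc1)(c1ccccc1)c1ccccc1 | intermediate
12 | 11-(6-methoxy-3,5-dimethyl-4-oxo-4H-pyran-2-yl)undecyl acetate | COc1oc(CCCCCCCCCCCOC(C)=O)c(C)c(=O)c1C | target

Total step count: 5. Longest linear sequence: 5 steps (steps 1 to 5); 5 and 9 enter as purchased.

Steps most likely to fail

1. Step 5. The carbonate carbonyl may be too weak an electrophile for the stabilised ylide, so that heating only causes slow decomposition. The tetrahedral adduct may also ionise, by loss of methoxide or of the enolate, and move the methyl group onto the C4 oxygen. The fallback uses known chemistry only, sets out from 5 and returns at 12.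
   - The dianion of methyl 2-methyl-3-oxopentanoate (NaH, then n-BuLi, THF, 0 °C, used in excess) would be acylated at its terminal carbon by lactone 5. This should give methyl 16-hydroxy-2,4-dimethyl-3,5-dioxohexadecanoate F1.
   - DBU in hot PhMe would close the enol lactone to 4-hydroxy-6-(11-hydroxyundecyl)-3,5-dimethyl-2H-pyran-2-one F2.
   - Fischer esterification (AcOH, cat. TsOH, 60 °C) would acetylate only the primary alcohol, since the vinylogous acid cannot hold an acetyl group under these conditions. The product would be 11-(4-hydroxy-3,5-dimethyl-2-oxo-2H-pyran-6-yl)undecyl acetate F3.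
   - MeOTf in CH2Cl2, followed by aq NaHCO3, would methylate the lactone carbonyl oxygen. This is the established way from 4-hydroxy-2-pyranones to 2-methoxy-4-pyranones, and it gives 12.

2. Step 4. Acylation of the ambident anion may take place at C5, at the C4 oxygen or at the ylide carbon. The sodium chelate may also open and deliver the E geometry, which cannot cyclise. The fallback reverses the order of events, sets out from 5 and returns at 11. The enol carbonate is made on a β-keto ester, where only one enolate oxygen gives a stable product, and the ylide is built last.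
   - Lactone 5 would be opened by the lithium enolate of tert-butyl propanoate (LiN(i-Pr)2, THF, −78 → 0 °C) to tert-butyl 14-hydroxy-2-methyl-3-oxotetradecanoate F4.
   - Acetylation (Ac2O, pyridine) would give tert-butyl 14-acetoxy-2-methyl-3-oxotetradecanoate F5.
   - O-acylation through the sodium chelate (NaH, ClCO2Me, THF) would give tert-butyl (Z)-14-acetoxy-3-(methoxycarbonyloxy)-2-methyltetradec-2-enoate F6.
   - CF3CO2H in CH2Cl2 would free (Z)-14-acetoxy-3-(methoxycarbonyloxy)-2-methyltetradec-2-enoic acid F7.
   - (COCl)2 with cat. DMF at 0 °C would give (Z)-14-acetoxy-3-(methoxycarbonyloxy)-2-methyltetradec-2-enoyl chloride F8.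
   - Two equivalents of ethylidenetriphenylphosphorane (EtPPh3Br, NaN(SiMe3)2, THF, −78 °C) would be C-acylated at the acid chloride with transylidation to give 11.

3. Step 2. Three processes may stall the acylation: enolisation of the lactone by the strongly basic 6, quenching of 6 by the acidic product, and alkoxide-initiated oligomerisation of 5. The fallback changes the electrophile to one that does not release a carbonyl group until work-up, sets out from 5 and returns at 7.
   - Lactone 5 would be opened with MeNH(OMe)·HCl and i-PrMgCl (THF, −10 °C) to 12-hydroxy-N-methoxy-N-methyldodecanamide F9.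
   - The lithium alkoxide of F9 (one extra equivalent of LiN(i-Pr)2) would be added to 6 at −78 °C.
   - The chelated tetrahedral adduct should persist until the aq NH4Cl quench, so no diketone is present while 6 is still in the flask. Work-up gives 7.

Further compounds
F1 | step 5 | methyl 16-hydroxy-2,4-dimethyl-3,5-dioxohexadecanoate (mixture of labile diastereomers) | COC(=O)C(C)C(=O)C(C)C(=O)CCCCCCCCCCCO
F2 | step 5 | 4-hydroxy-6-(11-hydroxyundecyl)-3,5-dimethyl-2H-pyran-2-one | Cc1c(O)c(C)c(CCCCCCCCCCCO)oc1=O
F3 | step 5 | 11-(4-hydroxy-3,5-dimethyl-2-oxo-2H-pyran-6-yl)undecyl acetate | Cc1c(O)c(C)c(CCCCCCCCCCCOC(C)=O)oc1=O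
F4 | step 4 | tert-butyl 14-hydroxy-2-methyl-3-oxotetradecanoate (racemic) | CC(C(=O)OC(C)(C)C)C(=O)CCCCCCCCCCCO
F5 | step 4 | tert-butyl 14-acetoxy-2-methyl-3-oxotetradecanoate (racemic) | CC(C(=O)OC(C)(C)C)C(=O)CCCCCCCCCCCOC(C)=O
F6 | step 4 | tert-butyl (Z)-14-acetoxy-3-(methoxycarbonyloxy)-2-methyltetradec-2-enoate | COC(=O)O/C(CCCCCCCCCCCOC(C)=O)=C(/C)C(=O)OC(C)(C)C
F7 | step 4 | (Z)-14-acetoxy-3-(methoxycarbonyloxy)-2-methyltetradec-2-enoic acid | COC(=O)O/C(CCCCCCCCCCCOC(C)=O)=C(/C)C(=O)O
F8 | step 4 | (Z)-14-acetoxy-3-(methoxycarbonyloxy)-2-methyltetradec-2-enoyl chloride | COC(=O)O/C(CCCCCCCCCCCOC(C)=O)=C(/C)C(=O)Cl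
F9 | step 2 | 12-hydroxy-N-methoxy-N-methyldodecanamide | CON(C)C(=O)CCCCCCCCCCCO
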